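## Analysis of the target

The target (25) is the C2-symmetric C50 carotenoid (2R,2′R)-2,2′-bis[(2E)-4-hydroxy-3-methylbut-2-en-1-yl]-β,β-carotene. It consists of two cyclohexene rings (ring A and ring A′) joined by an all-E nonaene chain C7–C7′, with a C5 branch on C2 and on C2′. The branch is lettered here C2–CaH2–CbH=Cc(CeH3)–CdH2OH; the rest follows carotenoid numbering (C16/C17 on C1, C18 on C5, C19 on C9, C20 on C13).

The only stereocentres are C2 and C2′, both R. Each is a CH between the quaternary C1 and C3H2. They are 22 bonds apart, so neither can steer the other and each has to be set absolutely. Because the molecule is built from two identical halves, any wrong enantiomer in the half reappears as the meso (2R,2′S) diastereomer, which cannot realistically be removed.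

The feature that decides the strategy is the array C1(C16,C17)–C2H(Ca)–C3–C4–C5(C18)=C6 in rings A and A′. An irregular C5 unit on C2 next to the gem-dimethyl carbon, beside a tetrasubstituted C5=C6 bond, is the footprint of an open-chain end group with a C1=C16 isopropenyl group that has closed its C1–C6 bond. This is the order of the presumed biosynthesis: the C5 unit is attached to C2 first, the ring is closed afterwards.

The sensitive groups are the undecaene chromophore (acid, light, oxygen, heat) and the two ionisable primary allylic alcohols. All acid chemistry must therefore be finished before the polyene exists, and the hydroxyl groups are best carried as esters. The hard points are the C2–Ca bond at a neopentyl-type position (it cannot be made by substitution on a preformed ring), the quaternary C1 next to C2, the tetrasubstituted C5=C6 bond, and the E geometry at Cb=Cc and along the chain.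

## Retrosynthetic reasoning

**25 ⇒ 24 (functional group change at Cd, Cd′).** Both CdH2OH groups are traced back to the ethyl esters of 24. An α-methyl enoate survives strong acid, ylides and a cold Grignard addition, so no protecting group is needed anywhere. One hydride reduction at the end must leave the polyene untouched.

**24 ⇒ 2 × 20 + 21 (C11=C12 and C11′=C12′).** The chain is cut symmetrically at the two bonds that a two-fold Wittig olefination forms. The central ten carbons (C12–C12′ with C20, C20′) are the commercial dialdehyde 21, and the problem is halved to the C22 phosphonium salt 20. The forward reaction has to deliver the all-E chain, which the usual thermal E/Z equilibration of carotenoids secures.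

**20 ⇒ 18 ⇒ 16 (C11–P, then C9–C10).** The allylic phosphonium salt comes from the tertiary divinyl carbinol 18 by ionisation and capture at the primary terminus. 18 comes from ketone 16 by addition of the vinyl reagent 17, which supplies C10 and C11. This is the shortest known way from a β-ionone-type ketone to a C15-type Wittig salt.

**16 ⇒ 15 (key disconnection, C1–C6 of ring A).** The ring is opened at the bond the biosynthetic cyclase makes. This removes the ring, the quaternary carbon and the tetrasubstituted alkene at once. What remains is the open-chain trienone 15, in which C2 is an ordinary acyclic stereocentre and C1 is an isopropenyl carbon. The forward step must protonate only C1=C16, close the six-membered ring through C6, place the new double bond at C5=C6 and leave C2 untouched. Because C5=C6 ends up inside the ring, its geometry in 15 (the C8=C9 bond in the numbering of 15) is irrelevant, which frees the chain synthesis from any control at that bond.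

**15 ⇒ 11 + 12, and 11 ⇒ 9 + 10 (C7–C8, then C5–C6).** The dienone is made from the methyl ketone 9 in two operations. The acetylide 10 adds to the ketone (C5–C6), and a propargyl Claisen rearrangement with the enol ether 12 forms C7–C8 and brings in C8, C9 and C19. Base then moves the allene into conjugation. The sequence gives an 8E/8Z mixture of 15, which the key step tolerates.

**9 ⇒ 8 + 7, 8 ⇒ 6 ⇒ 5 (Cb=Cc, redox adjustment).** The E-trisubstituted Cb=Cc bond with Cd and Ce comes from the stabilised ylide 7 and the aldehyde 8. The ester carbon of 5 is Cb, so 5 is reduced to diol 6 and both carbinols are re-oxidised; the aldehyde is olefinated as it forms.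

**5 ⇒ 3 + 4 (C1–C2).** In the open chain C2 is β to the ester carbon Cb, the only carbonyl relationship that allows a catalytic asymmetric C–C bond formation at C2. Rhodium-catalysed conjugate addition of the isopropenyl boron reagent 4 to the (E)-enoate 3 sets the single stereocentre of each half under catalyst control and installs C1, C16 and C17.

**3 ⇒ 1 + 2 (C2=Ca).** Cross-metathesis of the two commercial alkenes 1 and 2 gives the (E)-enoate; 1 supplies C2–C5 and C18, 2 supplies Ca and Cb.

## Alternatives that were turned down

**Alternative 1:** the textbook route keeps ring A from the start and disconnects C2–Ca and C6–C7.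
- Forward: asymmetric conjugate addition to the cyclic enone A1 with methylation of the enolate (C2 and quaternary C1), methylation at C5 to give ketone A2, enol triflate A3, then a palladium-catalysed coupling at C6 to reach 16.
- Why not: the nucleophile needed at C2 is an allyl-type C5 unit. Allyl metals add 1,2 to enones or react through their γ-terminus, which would give the branched isomer. Only a one-carbon or vinyl handle can therefore be introduced, and Ca–Ce must then be built in four or five further steps at a centre shielded by C1.
- The ring offers no stereochemical advantage, because C2 is its only stereocentre.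
- The closing coupling at a tetrasubstituted triflate flanked by a quaternary carbon belongs to the slowest class of such couplings.
- By count, about ten steps would be needed to reach 16, against seven here.

**Alternative 2:** follow the biosynthetic order literally: build the acyclic C50 diol A4 and close both rings (C1–C6 and C1′–C6′) in the last step.
- Forward: a C50 carotenoid β-cyclase, a membrane-bound enzyme of the lycopene cyclase class. No small reagent can do this, since any acid able to protonate C1=C16 attacks the undecaene first.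
- Why not: A4 needs defined 5E,5′E geometry, which the chosen route is free to ignore.
- A4 is a more fragile acyclic polyene than any intermediate used here.
- The enzyme is an integral membrane protein acting on a water-insoluble substrate, so turnover with added substrate outside the cell cannot be relied on.
- The risk would sit in the last step on the most valuable material, and no step is saved.

**Alternative 3:** create C2 and ring A in one step from an achiral precursor.
- Forward: enantioselective proton-initiated cyclisation of A5, in which C1=C2 is a tetrasubstituted isopropylidene group. A chiral Brønsted acid (a BINOL-type acid activated by a tin Lewis acid) would deliver the proton to C2 while C6 attacks C1.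
- Why not: the acid would have to tell apart the two faces of an alkene whose C2 substituents are two CH2 chains (C3 and Ca), with no steric or electronic bias.
- Protonation at C1 instead of C2 gives an equally tertiary cation.
- The terminating alkene is part of an electron-poor dienone and needs a far stronger acid than such chiral acids provide.
- Any shortfall in enantioselectivity becomes the inseparable meso diastereomer after dimerisation.

Key step: step 7

Assumption: carbinol centres that are erased later (in 6, 11, 13, 18), the allene axis of 14 and the C8=C9 geometry of 15 are carried as mixtures; only the centre that becomes C2 is controlled.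

## Route

Step 1
Reactants: 1 hex-5-en-2-one; 2 ethyl acrylate
Product: 3 ethyl (2E)-6-oxohept-2-enoate
Conditions: 2 (3 equiv), second-generation Grubbs catalyst (2 mol %), CH2Cl2, 40 °C
Reagents that add atoms: ethyl acrylate (2), C=CC(=O)OCC
Why: Olefin cross-metathesis between an unhindered terminal alkene and an acrylate is selective for the cross product and gives the E-enoate; the ketone is inert.

Step 2
Reactants: 3 ethyl (2E)-6-oxohept-2-enoate; 4 potassium trifluoro(prop-1-en-2-yl)borate
Product: 5 ethyl (3R)-6-oxo-3-(prop-1-en-2-yl)heptanoate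
Conditions: [Rh(cod)2]BF4 (3 mol %; cod = 1,5-cyclooctadiene), (S)-BINAP (3.3 mol %), 4 (2.5 equiv), toluene/H2O 4:1, 100 °C
Reagents that add atoms: potassium trifluoro(prop-1-en-2-yl)borate (4), [K+].C=C(C)[B-](F)(F)F
Why: Rhodium-catalysed asymmetric conjugate addition of an alkenylboron reagent (Hayashi–Miyaura type) to an (E)-enoate. In the accepted model (S)-BINAP delivers the alkenyl group to the α-si face, which makes the new centre R (isopropenyl > CH2CO2Et > CH2CH2COCH3); the antipodal ligand would be used if the sense proved opposite. The water-rich medium should protonate the rhodium enolate before it can reach the ketone.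

Step 3
Reactants: 5 ethyl (3R)-6-oxo-3-(prop-1-en-2-yl)heptanoate
Product: 6 (3R)-3-(prop-1-en-2-yl)heptane-1,6-diol (both C6 epimers)
Conditions: LiAlH4, THF, 0 °C; aqueous work-up
Reagents that add atoms: none
Why: Hydride reduction of ester and ketone together avoids having to tell the two carbonyls apart; the stereocentre is β to the ester and cannot epimerise.

Step 4
Reactants: 6 (3R)-3-(prop-1-en-2-yl)heptane-1,6-diol; 7 ethyl 2-(triphenyl-λ5-phosphanylidene)propanoate
Product: 9 ethyl (2E,5R)-2-methyl-8-oxo-5-(prop-1-en-2-yl)non-2-enoate, via keto aldehyde 8 (not isolated)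
Conditions: Dess–Martin periodinane (2.4 equiv), CH2Cl2, rt; then 7 (1.3 equiv), rt
Reagents that add atoms: ethyl 2-(triphenyl-λ5-phosphanylidene)propanoate (7), CCOC(=O)C(C)=P(c1ccccc1)(c1ccccc1)c1ccccc1
Why: Tandem alcohol oxidation and Wittig olefination; the stabilised α-methyl ylide reacts only with the aldehyde, not the methyl ketone, and gives the E-trisubstituted enoate. Trapping the keto aldehyde as it forms avoids its intramolecular aldol reaction.

Step 5
Reactants: 9 ethyl (2E,5R)-2-methyl-8-oxo-5-(prop-1-en-2-yl)non-2-enoate; 10 ethynylmagnesium bromide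
Product: 11 ethyl (2E,5R)-8-hydroxy-2,8-dimethyl-5-(prop-1-en-2-yl)dec-2-en-9-ynoate (both C8 epimers)
Conditions: 10 (1.3 equiv), THF, −20 to 0 °C; then aq. NH4Cl
Reagents that add atoms: ethynylmagnesium bromide (10), C#C[Mg]Br
Why: 1,2-Addition of an alkynyl Grignard reagent to a methyl ketone; this mild nucleophile leaves the conjugated, α-branched ester alone.

Step 6
Reactants: 11 ethyl (2E,5R)-8-hydroxy-2,8-dimethyl-5-(prop-1-en-2-yl)dec-2-en-9-ynoate; 12 2-methoxypropene
Product: 15 ethyl (2E,5R,10E)-2,8-dimethyl-12-oxo-5-(prop-1-en-2-yl)trideca-2,8,10-trienoate (8E/8Z mixture), via propargyl isopropenyl ether 13 (not isolated), via allenyl ketone 14 (not isolated)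
Conditions: 12 (4 equiv), pyridinium p-toluenesulfonate (1 mol %), toluene, sealed vessel, 95 °C; then NaOEt (0.1 equiv), EtOH, 0 °C
Reagents that add atoms: 2-methoxypropene (12), COC(C)=C
Why: Saucy–Marbet propargyl Claisen rearrangement (trans-etherification, [3,3] shift to the β-allenyl ketone), then base-mediated isomerisation of the allene into the conjugated dienone. The new C10=C11 bond should be E, and the 8E/8Z mixture is accepted because step 7 erases that geometry.

Step 7
Reactants: 15 ethyl (2E,5R,10E)-2,8-dimethyl-12-oxo-5-(prop-1-en-2-yl)trideca-2,8,10-trienoate (8E/8Z mixture)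
Product: 16 ethyl (2E)-2-methyl-4-[(1R)-2,2,4-trimethyl-3-[(1E)-3-oxobut-1-en-1-yl]cyclohex-3-en-1-yl]but-2-enoate
Conditions: 96% H2SO4 (excess), CH2Cl2, −20 to 0 °C, short contact; poured onto ice
Reagents that add atoms: none
Why: Markovnikov protonation of the isopropenyl group (C1=C16) gives the tertiary C1 cation, which is captured by C6 of the C5=C6 bond through a chair-like transition state; the C5 cation then loses a proton. The closest known reaction type is the acid cyclisation of pseudoionone-type trienones to β-ionones and of their C2-methyl homologues to irones. Ring A closes in a 6-endo-trig cation–olefin mode (C1–C6 bond, both C5 and C6 inside the ring), creating quaternary C1 and the tetrasubstituted alkene. No new stereocentre is formed; the R centre from step 2 is carried through as C2. The step is convergent: 8E and 8Z isomers of 15 give the same ring, and ring double-bond isomers formed first are re-protonated in the medium until the C5=C6 isomer, conjugated with C7=C8–C9=O, is reached. Chemoselectivity of protonation is secured because C1=C16 is the only isolated electron-rich alkene; Cb=Cc and C7=C8 are conjugated to carbonyl groups that are O-protonated in this medium. The selectivity that matters most is ring closure outrunning loss of the C2 proton or a 1,2-hydride shift at the C1 cation; participation of the C5=C6 π bond four atoms away and the low temperature secure it. Four- or five-membered closure onto Cb=Cc is disfavoured by ring strain and would place positive charge next to the ester.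

Step 8
Reactants: 16 ethyl (2E)-2-methyl-4-[(1R)-2,2,4-trimethyl-3-[(1E)-3-oxobut-1-en-1-yl]cyclohex-3-en-1-yl]but-2-enoate; 17 vinylmagnesium bromide
Product: 18 ethyl (2E)-4-[(1R)-3-[(1E)-3-hydroxy-3-methylpenta-1,4-dien-1-yl]-2,2,4-trimethylcyclohex-3-en-1-yl]-2-methylbut-2-enoate (both carbinol epimers)
Conditions: 17 (1.2 equiv), THF, −50 to −20 °C; then aq. NH4Cl
Reagents that add atoms: vinylmagnesium bromide (17), C=C[Mg]Br
Why: 1,2-Grignard addition to the methyl ketone, as in the classical conversion of β-ionone into its vinyl carbinol; at low temperature and near-stoichiometric reagent the α-methyl enoate should react far more slowly than the ketone.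

Step 9
Reactants: 18 ethyl (2E)-4-[(1R)-3-[(1E)-3-hydroxy-3-methylpenta-1,4-dien-1-yl]-2,2,4-trimethylcyclohex-3-en-1-yl]-2-methylbut-2-enoate; 19 triphenylphosphine hydrobromide
Product: 20 [(2E,4E)-5-{(5R)-5-[(2E)-4-ethoxy-3-methyl-4-oxobut-2-en-1-yl]-2,6,6-trimethylcyclohex-1-en-1-yl}-3-methylpenta-2,4-dien-1-yl]triphenylphosphonium bromide
Conditions: 19 (1.05 equiv), EtOH, 0 °C to rt
Reagents that add atoms: triphenylphosphine hydrobromide (19), [Br-].[PH+](c1ccccc1)(c1ccccc1)c1ccccc1
Why: Ionisation of the tertiary bis-allylic alcohol to a pentadienyl cation and capture by the phosphine at the primary terminus (allylic transposition) gives the conjugated 9E salt, which can be purified by crystallisation. The ester and the isolated alkenes are inert to this mild acid.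

Step 10
Reactants: 20 the phosphonium bromide of step 9 (2.2 equiv); 21 (2E,4E,6E)-2,7-dimethylocta-2,4,6-trienedial
Product: 24 diethyl (2E,2′E)-4,4′-[(2R,2′R)-β,β-carotene-2,2′-diyl]bis(2-methylbut-2-enoate), via phosphonium ylide 22 (not isolated), via mono-olefinated apocarotenal 23 (not isolated)
Conditions: NaOEt, EtOH/CH2Cl2, 0 °C to rt, argon, dark; then n-heptane, reflux
Reagents that add atoms: (2E,4E,6E)-2,7-dimethylocta-2,4,6-trienedial (21), O=C/C(C)=C/C=C/C=C(C)/C=O
Why: Two-fold Wittig olefination forms C11=C12 and C11′=C12′ and joins the halves. The semi-stabilised ylide gives E/Z mixtures at the new bonds, which thermal equilibration should funnel to the all-E isomer. Ethoxide in ethanol cannot change the ethyl esters.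

Step 11
Reactants: 24 diethyl (2E,2′E)-4,4′-[(2R,2′R)-β,β-carotene-2,2′-diyl]bis(2-methylbut-2-enoate)
Product: 25 (2R,2′R)-2,2′-bis[(2E)-4-hydroxy-3-methylbut-2-en-1-yl]-β,β-carotene
Conditions: i-Bu2AlH (5 equiv), CH2Cl2, −78 to −40 °C, dark; aq. potassium sodium tartrate
Reagents that add atoms: none
Why: 1,2-Reduction of the two α,β-unsaturated esters to the primary allylic alcohols; the esters are not conjugated with the chromophore and the polyene does not react with the aluminium hydride at low temperature.

## Compound list

1 | hex-5-en-2-one | CC(=O)CCC=C | starting material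
2 | ethyl acrylate | C=CC(=O)OCC | starting material
3 | ethyl (2E)-6-oxohept-2-enoate | CCOC(=O)/C=C/CCC(C)=O | intermediate
4 | potassium trifluoro(prop-1-en-2-yl)borate | [K+].C=C(C)[B-](F)(F)F | starting material
5 | ethyl (3R)-6-oxo-3-(prop-1-en-2-yl)heptanoate | CCOC(=O)C[C@@H](CCC(C)=O)C(C)=C | intermediate
6 | (3R)-3-(prop-1-en-2-yl)heptane-1,6-diol (C6 epimers) | OCC[C@@H](CCC(C)O)C(C)=C | intermediate
7 | ethyl 2-(triphenyl-λ5-phosphanylidene)propanoate | CCOC(=O)C(C)=P(c1ccccc1)(c1ccccc1)c1ccccc1 | starting material
8 | (3R)-6-oxo-3-(prop-1-en-2-yl)heptanal | O=CC[C@@H](CCC(C)=O)C(C)=C | intermediate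
9 | ethyl (2E,5R)-2-methyl-8-oxo-5-(prop-1-en-2-yl)non-2-enoate | CCOC(=O)/C(C)=C/C[C@@H](CCC(C)=O)C(C)=C | intermediate
10 | ethynylmagnesium bromide | C#C[Mg]Br | starting material
11 | ethyl (2E,5R)-8-hydroxy-2,8-dimethyl-5-(prop-1-en-2-yl)dec-2-en-9-ynoate (C8 epimers) | CCOC(=O)/C(C)=C/C[C@@H](CCC(C)(O)C#C)C(C)=C | intermediate
12 | 2-methoxypropene | COC(C)=C | starting material
13 | ethyl (2E,5R)-2,8-dimethyl-5-(prop-1-en-2-yl)-8-(prop-1-en-2-yloxy)dec-2-en-9-ynoate | CCOC(=O)/C(C)=C/C[C@@H](CCC(C)(OC(C)=C)C#C)C(C)=C | intermediate
14 | ethyl (2E,5R)-2,8-dimethyl-12-oxo-5-(prop-1-en-2-yl)trideca-2,8,9-trienoate | CCOC(=O)/C(C)=C/C[C@@H](CCC(C)=C=CCC(C)=O)C(C)=C | intermediate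
15 | ethyl (2E,5R,10E)-2,8-dimethyl-12-oxo-5-(prop-1-en-2-yl)trideca-2,8,10-trienoate (8E/8Z mixture) | CCOC(=O)/C(C)=C/C[C@@H](CCC(C)=C/C=C/C(C)=O)C(C)=C | intermediate
16 | ethyl (2E)-2-methyl-4-[(1R)-2,2,4-trimethyl-3-[(1E)-3-oxobut-1-en-1-yl]cyclohex-3-en-1-yl]but-2-enoate | CCOC(=O)/C(C)=C/C[C@H]1CCC(C)=C(/C=C/C(C)=O)C1(C)C | intermediate
17 | vinylmagnesium bromide | C=C[Mg]Br | starting material
18 | ethyl (2E)-4-[(1R)-3-[(1E)-3-hydroxy-3-methylpenta-1,4-dien-1-yl]-2,2,4-trimethylcyclohex-3-en-1-yl]-2-methylbut-2-enoate (carbinol epimers) | CCOC(=O)/C(C)=C/C[C@H]1CCC(C)=C(/C=C/C(C)(O)C=C)C1(C)C | intermediate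
19 | triphenylphosphine hydrobromide | [Br-].[PH+](c1ccccc1)(c1ccccc1)c1ccccc1 | starting material
20 | [(2E,4E)-5-{(5R)-5-[(2E)-4-ethoxy-3-methyl-4-oxobut-2-en-1-yl]-2,6,6-trimethylcyclohex-1-en-1-yl}-3-methylpenta-2,4-dien-1-yl]triphenylphosphonium bromide | CCOC(=O)/C(C)=C/C[C@H]1CCC(C)=C(/C=C/C(C)=C/C[P+](c2ccccc2)(c2ccccc2)c2ccccc2)C1(C)C.[Br-] | intermediate
21 | (2E,4E,6E)-2,7-dimethylocta-2,4,6-trienedial | O=C/C(C)=C/C=C/C=C(C)/C=O | starting material
22 | ethyl (2E)-2-methyl-4-[(1R)-2,2,4-trimethyl-3-[(1E,3E)-3-methyl-5-(triphenyl-λ5-phosphanylidene)penta-1,3-dien-1-yl]cyclohex-3-en-1-yl]but-2-enoate | CCOC(=O)/C(C)=C/C[C@H]1CCC(C)=C(/C=C/C(C)=C/C=P(c2ccccc2)(c2ccccc2)c2ccccc2)C1(C)C | intermediate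
23 | ethyl (2E)-4-[(1R)-3-[(1E,3E,5E,7E,9E,11E)-3,7,12-trimethyl-13-oxotrideca-1,3,5,7,9,11-hexaen-1-yl]-2,2,4-trimethylcyclohex-3-en-1-yl]-2-methylbut-2-enoate | CCOC(=O)/C(C)=C/C[C@H]1CCC(C)=C(/C=C/C(C)=C/C=C/C(C)=C/C=C/C=C(C)/C=O)C1(C)C | intermediate
24 | diethyl (2E,2′E)-4,4′-[(2R,2′R)-β,β-carotene-2,2′-diyl]bis(2-methylbut-2-enoate) | CCOC(=O)/C(C)=C/C[C@H]1CCC(C)=C(/C=C/C(C)=C/C=C/C(C)=C/C=C/C=C(C)/C=C/C=C(C)/C=C/C2=C(C)CC[C@H](C/C=C(C)/C(=O)OCC)C2(C)C)C1(C)C | intermediate
25 | (2R,2′R)-2,2′-bis[(2E)-4-hydroxy-3-methylbut-2-en-1-yl]-β,β-carotene | CC1=C(/C=C/C(C)=C/C=C/C(C)=C/C=C/C=C(C)/C=C/C=C(C)/C=C/C2=C(C)CC[C@H](C/C=C(\C)CO)C2(C)C)C(C)(C)[C@@H](C/C=C(\C)CO)CC1 | target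

## Step count and least certain steps

Total: 11 steps. Longest linear sequence: 11 steps (1 → 25). Compounds 2, 4, 7, 10, 12, 17, 19 and 21 are purchased.

**Step 7 (key step).** During the strong-acid equilibration that funnels the double-bond isomers to the conjugated one, the C1 cation may lose the proton on C2 (isopropenyl to isopropylidene) or undergo a 1,2-hydride shift before the ring closes. Either process would erode the configuration at C2. Conversion of the non-conjugated ring isomers may also stay incomplete.
Fallback, from 15 back to 16: separate ring closure from double-bond placement. Kinetic closure with chlorosulfonic acid in CH2Cl2 at −78 °C for a few minutes should give mainly the non-conjugated isomer, ethyl (2E)-2-methyl-4-[(1R)-4,6,6-trimethyl-5-[(1E)-3-oxobut-1-en-1-yl]cyclohex-3-en-1-yl]but-2-enoate F1 (mixture at the ring carbon bearing the enone chain). The double bond is then moved into conjugation under base (catalytic NaOEt in EtOH) through the extended enolate, giving 16 without further exposure of C2 to acid.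

**Step 2.** The rhodium enolate formed after alkenyl transfer may be trapped by the C6 ketone (intramolecular aldol to a cyclopentanol) instead of being protonated. The boron reagent may also be protodeboronated before it inserts into the moderately reactive enoate, and facial selectivity may fall short.
Fallback, from 1 back to 5: mask the ketone first. Ketalisation of 1 with ethane-1,2-diol (TsOH, benzene, reflux) gives 2-(but-3-en-1-yl)-2-methyl-1,3-dioxolane F2. Cross-metathesis with 2 gives ethyl (2E)-5-(2-methyl-1,3-dioxolan-2-yl)pent-2-enoate F3. The conjugate addition of 4, now free of the aldol pathway and open to more forcing conditions, gives ethyl (3R)-4-methyl-3-[2-(2-methyl-1,3-dioxolan-2-yl)ethyl]pent-4-enoate F4. Aqueous HCl in acetone returns 5.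

**Step 6.** At the temperature of the propargyl Claisen rearrangement the acid catalyst may isomerise the isopropenyl group or dehydrate the hindered tertiary propargylic alcohol instead of etherifying it. The allenyl ketone may also oligomerise before it is isomerised.
Fallback, from 9 back to 15: build the dienone by carbonyl chemistry instead. Addition of 17 to 9 gives the tertiary vinyl carbinol ethyl (2E,5R)-8-hydroxy-2,8-dimethyl-5-(prop-1-en-2-yl)deca-2,9-dienoate F5. Oxidative 1,3-transposition with pyridinium chlorochromate, [C5H5NH][CrO3Cl], in CH2Cl2 gives the enal ethyl (2E,5R)-2,8-dimethyl-10-oxo-5-(prop-1-en-2-yl)deca-2,8-dienoate F6 (8E/8Z). Wittig olefination with 1-(triphenyl-λ5-phosphanylidene)propan-2-one gives 15.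

**Step 8.** The Grignard reagent may also add to the ethyl ester, or enolise the methyl ketone, so that conversion and chemoselectivity cannot both be kept high.
Fallback, from 16 directly to 25: reverse the polarity of the final olefination so that no organometallic reagent meets the ester. Horner–Wadsworth–Emmons reaction of 16 with diethyl cyanomethylphosphonate (NaH, THF) gives ethyl (2E)-4-[(1R)-3-[(1E,3E)-4-cyano-3-methylbuta-1,3-dien-1-yl]-2,2,4-trimethylcyclohex-3-en-1-yl]-2-methylbut-2-enoate F7. i-Bu2AlH reduces the nitrile to the aldehyde and the ester to the alcohol in one operation, giving (2E,4E)-5-{(5R)-5-[(2E)-4-hydroxy-3-methylbut-2-en-1-yl]-2,6,6-trimethylcyclohex-1-en-1-yl}-3-methylpenta-2,4-dienal F8. Two-fold Wittig reaction of F8 (2 equiv) with the bis-ylide from [(2E,4E,6E)-2,7-dimethylocta-2,4,6-triene-1,8-diyl]bis(triphenylphosphonium) dibromide F9 (NaOMe, MeOH/CH2Cl2), followed by thermal isomerisation, gives 25.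

## Further compounds

F1 | step 7 | ethyl (2E)-2-methyl-4-[(1R)-4,6,6-trimethyl-5-[(1E)-3-oxobut-1-en-1-yl]cyclohex-3-en-1-yl]but-2-enoate | CCOC(=O)/C(C)=C/C[C@H]1CC=C(C)C(/C=C/C(C)=O)C1(C)C
F2 | step 2 | 2-(but-3-en-1-yl)-2-methyl-1,3-dioxolane | CC1(CCC=C)OCCO1
F3 | step 2 | ethyl (2E)-5-(2-methyl-1,3-dioxolan-2-yl)pent-2-enoate | CCOC(=O)/C=C/CCC1(C)OCCO1
F4 | step 2 | ethyl (3R)-4-methyl-3-[2-(2-methyl-1,3-dioxolan-2-yl)ethyl]pent-4-enoate | CCOC(=O)C[C@@H](CCC1(C)OCCO1)C(C)=C
F5 | step 6 | ethyl (2E,5R)-8-hydroxy-2,8-dimethyl-5-(prop-1-en-2-yl)deca-2,9-dienoate | CCOC(=O)/C(C)=C/C[C@@H](CCC(C)(O)C=C)C(C)=C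
F6 | step 6 | ethyl (2E,5R)-2,8-dimethyl-10-oxo-5-(prop-1-en-2-yl)deca-2,8-dienoate | CCOC(=O)/C(C)=C/C[C@@H](CCC(C)=CC=O)C(C)=C
F7 | step 8 | ethyl (2E)-4-[(1R)-3-[(1E,3E)-4-cyano-3-methylbuta-1,3-dien-1-yl]-2,2,4-trimethylcyclohex-3-en-1-yl]-2-methylbut-2-enoate | CCOC(=O)/C(C)=C/C[C@H]1CCC(C)=C(/C=C/C(C)=C/C#N)C1(C)C
F8 | step 8 | (2E,4E)-5-{(5R)-5-[(2E)-4-hydroxy-3-methylbut-2-en-1-yl]-2,6,6-trimethylcyclohex-1-en-1-yl}-3-methylpenta-2,4-dienal | OC/C(C)=C/C[C@H]1CCC(C)=C(/C=C/C(C)=C/C=O)C1(C)C
F9 | step 8 | [(2E,4E,6E)-2,7-dimethylocta-2,4,6-triene-1,8-diyl]bis(triphenylphosphonium) dibromide | c1ccccc1[P+](c1ccccc1)(c1ccccc1)C/C(C)=C/C=C/C=C(C)/C[P+](c1ccccc1)(c1ccccc1)c1ccccc1.[Br-].[Br-]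
A1 | alternative 1 | 2-methylcyclohex-2-en-1-one | CC1=CCCCC1=O
A2 | alternative 1 | ethyl (2E)-2-methyl-4-[(1R)-2,2,4-trimethyl-3-oxocyclohexyl]but-2-enoate | CCOC(=O)/C(C)=C/C[C@H]1CCC(C)C(=O)C1(C)C
A3 | alternative 1 | ethyl (2E)-2-methyl-4-[(1R)-2,2,4-trimethyl-3-{[(trifluoromethyl)sulfonyl]oxy}cyclohex-3-en-1-yl]but-2-enoate | CCOC(=O)/C(C)=C/C[C@H]1CCC(C)=C(OS(=O)(=O)C(F)(F)F)C1(C)C
A4 | alternative 2 | (2R,2′R)-2,2′-bis[(2E)-4-hydroxy-3-methylbut-2-en-1-yl]-1,16,1′,16′-tetradehydro-1,2,1′,2′-tetrahydro-ψ,ψ-carotene | C=C(C)[C@@H](C/C=C(\C)CO)CC/C(C)=C/C=C/C(C)=C/C=C/C(C)=C/C=C/C=C(C)/C=C/C=C(C)/C=C/C=C(C)/CC[C@H](C/C=C(\C)CO)C(C)=C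
A5 | alternative 3 | ethyl (2E,10E)-2,8-dimethyl-12-oxo-5-(propan-2-ylidene)trideca-2,8,10-trienoate | CCOC(=O)/C(C)=C/CC(CCC(C)=C/C=C/C(C)=O)=C(C)C
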